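## Retrosynthetic overview

1. The C3–heptenyl bond is made late by Stille coupling of bromo epoxy-enone 21 (ring plus side chain, C12) with (E)-heptenylstannane 9 (C7); ketal hydrolysis, C5 reduction and ester cleavage follow.
2. The oxirane of 21 comes from dienone 20 by hydroxyl-directed, tartrate-mediated nucleophilic epoxidation; the side chain of 20 comes from ylide 4 and the aldehyde made by ozonolysis of allyl dienone 18.
3. 18 comes from phenol 17 by oxidative dearomatisation; 17 comes from benzoate 13 by O-allylation, Claisen rearrangement and ester reduction.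
4. 13 comes from a Diels–Alder/aromatisation of 2-methoxyfuran 10 with bromoalkynoate 11.
5. Ring order: the six-membered carbocycle first (as a benzene ring in step 6, dearomatised in step 10), the oxirane second (step 12).

Assumption: D-(−)-diisopropyl tartrate is taken to give the (1S,6R) epoxide 21 (mirror image of the natural ambuic acid series obtained with the L-tartrate); if the sense proves opposite, the L-tartrate is used with nothing else changed.

Ring positions in the text follow the 7-oxabicyclo[4.1.0]hept-3-ene names: C1 quaternary epoxide carbon, C2 ketone, C3 heptenyl, C4 CH2OH, C5 carbinol, C6 epoxide CH. The target is (1S,5R,6S), with the C5 hydroxyl anti to the oxirane oxygen.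

## Route

Step 1
Reactants: 1 2-bromopropanoic acid (racemic)
Product: 2 tert-butyl 2-bromopropanoate (racemic)
Conditions: isobutene (excess), H2SO4 (cat.), CH2Cl2, sealed vessel, rt
Reagents that add atoms: 2-methylpropene (isobutene), C=C(C)C
Why: Acid-catalysed addition of the carboxylic acid to isobutene (tert-butyl esterification) installs an acid-labile ester that survives the later basic and oxidative steps; the racemic α-centre is erased in step 3.

Step 2
Reactants: 2 tert-butyl 2-bromopropanoate
Product: 3 (1-tert-butoxy-1-oxopropan-2-yl)triphenylphosphonium bromide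
Conditions: PPh3, toluene, 70 °C
Reagents that add atoms: triphenylphosphine, c1ccc(cc1)P(c1ccccc1)c1ccccc1
Why: SN2 quaternisation of PPh3 by the activated secondary α-bromo ester gives the phosphonium salt, which precipitates.

Step 3
Reactants: 3 (1-tert-butoxy-1-oxopropan-2-yl)triphenylphosphonium bromide
Product: 4 tert-butyl 2-(triphenyl-λ5-phosphanylidene)propanoate
Conditions: NaOH (1 M aq), CH2Cl2, 0 °C to rt
Reagents that add atoms: none
Why: Deprotonation of the acidic α-CH gives the ester-stabilised Wittig ylide, which is stable enough to isolate.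

Step 4
Reactants: 5 hept-1-yne
Product: 7 (1E)-1-iodohept-1-ene, via (E)-hept-1-enylzirconocene chloride 6 (not isolated)
Conditions: Cp2Zr(H)Cl, THF, rt; then I2, 0 °C
Reagents that add atoms: iodine, [I][I]
Why: Hydrozirconation adds Zr–H syn with zirconium on the terminal carbon, and iodinolysis of the C–Zr bond proceeds with retention, so only the E iodide forms.

Step 5
Reactants: 7 (1E)-1-iodohept-1-ene
Product: 9 tributyl[(1E)-hept-1-en-1-yl]stannane, via (1E)-hept-1-en-1-yllithium 8 (not isolated)
Conditions: t-BuLi (2.1 equiv), Et2O, −78 °C; then Bu3SnCl, −78 °C to rt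
Reagents that add atoms: tributyltin chloride, CCCC[Sn](Cl)(CCCC)CCCC
Why: Iodine–lithium exchange and stannylation both retain the alkene geometry, giving the isomerically pure E stannane.

Step 6
Reactants: 10 2-methoxyfuran, 11 methyl 3-bromoprop-2-ynoate
Product: 13 methyl 2-bromo-3-hydroxy-6-methoxybenzoate, via oxanorbornadiene adduct 12 (not isolated)
Conditions: toluene, 0 °C to 40 °C; then TsOH·H2O (cat.), rt
Reagents that add atoms: none
Why: In this polarity-matched Diels–Alder reaction the nucleophilic furan C5 bonds to the bromine-bearing β-carbon of the ynoate and the methoxy-bearing C2 to the ester-bearing carbon; the 1-methoxy-7-oxanorbornadiene then opens at its acetal C–O bond and tautomerises to the p-methoxyphenol, placing OH next to C–Br and OMe next to the ester.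

Step 7
Reactants: 13 methyl 2-bromo-3-hydroxy-6-methoxybenzoate, 14 3-bromoprop-1-ene (allyl bromide)
Product: 15 methyl 2-bromo-6-methoxy-3-(prop-2-en-1-yloxy)benzoate
Conditions: K2CO3, DMF, rt
Reagents that add atoms: none
Why: Williamson O-allylation of the acidic ortho-bromophenol is clean and masks the phenol as the group used in step 8.

Step 8
Reactants: 15 methyl 2-bromo-6-methoxy-3-(prop-2-en-1-yloxy)benzoate
Product: 16 methyl 2-bromo-3-hydroxy-6-methoxy-4-(prop-2-en-1-yl)benzoate
Conditions: N,N-diethylaniline, 190 °C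
Reagents that add atoms: none
Why: The aromatic Claisen rearrangement ([3,3]-sigmatropic) can deliver the allyl group only to the one free ortho carbon, the other being blocked by bromine, and tautomerisation restores the phenol.

Step 9
Reactants: 16 methyl 2-bromo-3-hydroxy-6-methoxy-4-(prop-2-en-1-yl)benzoate
Product: 17 2-bromo-3-(hydroxymethyl)-4-methoxy-6-(prop-2-en-1-yl)phenol
Conditions: (i-Bu)2AlH (4 equiv), CH2Cl2, −78 °C to 0 °C; aq KNaC4H4O6 work-up
Reagents that add atoms: none
Why: Aluminium hydride reduction of the methyl ester gives the benzylic alcohol; the aryl bromide and terminal alkene are inert and the phenol is only deprotonated.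

Step 10
Reactants: 17 2-bromo-3-(hydroxymethyl)-4-methoxy-6-(prop-2-en-1-yl)phenol
Product: 18 2-bromo-3-(hydroxymethyl)-4,4-dimethoxy-6-(prop-2-en-1-yl)cyclohexa-2,5-dien-1-one
Conditions: PhI(OAc)2, MeOH, 0 °C
Reagents that add atoms: methanol, CO
Why: In this oxidative dearomatisation the phenoxenium ion is trapped by methanol at the methoxy-bearing para carbon, giving the quinone monoketal in which the future C2 carbonyl is free and the future C5 carbonyl is masked.

Step 11
Reactants: 18 2-bromo-3-(hydroxymethyl)-4,4-dimethoxy-6-(prop-2-en-1-yl)cyclohexa-2,5-dien-1-one, 4 tert-butyl 2-(triphenyl-λ5-phosphanylidene)propanoate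
Product: 20 tert-butyl (2E)-4-[5-bromo-4-(hydroxymethyl)-3,3-dimethoxy-6-oxocyclohexa-1,4-dien-1-yl]-2-methylbut-2-enoate, via dienone acetaldehyde 19 (not isolated)
Conditions: O3, NaHCO3, CH2Cl2/MeOH, −78 °C (Sudan red 7B end point); Me2S, −78 °C to rt; then 4 (1.5 equiv), CH2Cl2, rt
Reagents that add atoms: none
Why: Ozonolysis is selective for the electron-rich terminal alkene over the two enone double bonds, and the Wittig reaction of the aldehyde with the ester-stabilised α-methyl ylide gives the trisubstituted enoate with the usual high E selectivity.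

Step 12
Reactants: 20 tert-butyl (2E)-4-[5-bromo-4-(hydroxymethyl)-3,3-dimethoxy-6-oxocyclohexa-1,4-dien-1-yl]-2-methylbut-2-enoate
Product: 21 tert-butyl (2E)-4-[(1S,6R)-3-bromo-4-(hydroxymethyl)-5,5-dimethoxy-2-oxo-7-oxabicyclo[4.1.0]hept-3-en-1-yl]-2-methylbut-2-enoate
Conditions: Ph3COOH (2 equiv), NaN(SiMe3)2 (3.3 equiv), D-(−)-diisopropyl tartrate (1.1 equiv), toluene, −65 °C to −50 °C, 48 h
Reagents that add atoms: triphenylmethyl hydroperoxide, OOC(c1ccccc1)(c1ccccc1)c1ccccc1
Why: In this Weitz–Scheffer-type nucleophilic epoxidation the sodium tartrate–trityl peroxide aggregate, to which the substrate alkoxide is bound, adds the peroxide face-selectively to C6 of the less substituted enone (the bromo alkene is tetrasubstituted and blocked), and enolate closure gives the cis-fused oxirane, setting C1 (S) and C6 (R) together.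

Step 13
Reactants: 21 tert-butyl (2E)-4-[(1S,6R)-3-bromo-4-(hydroxymethyl)-5,5-dimethoxy-2-oxo-7-oxabicyclo[4.1.0]hept-3-en-1-yl]-2-methylbut-2-enoate, 9 tributyl[(1E)-hept-1-en-1-yl]stannane
Product: 23 tert-butyl (2E)-4-[(1S,6R)-3-[(1E)-hept-1-en-1-yl]-4-(hydroxymethyl)-2,5-dioxo-7-oxabicyclo[4.1.0]hept-3-en-1-yl]-2-methylbut-2-enoate, via coupled dimethyl ketal 22 (not isolated)
Conditions: 9 (1.5 equiv), Pd2(dba)3 (5 mol %), AsPh3 (20 mol %), toluene, 100 °C; evaporate; then 48% aq HF, MeCN, 0 °C to rt
Reagents that add atoms: water, O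
Why: In the Stille cross-coupling the α-bromo enone adds oxidatively to zerovalent palladium, the alkenyl group transfers from tin with retention of E geometry and reductive elimination joins the two fragments; aqueous HF then hydrolyses the dimethyl ketal to the C5 ketone without touching the epoxide stereocentres or the tert-butyl ester.

Step 14
Reactants: 23 tert-butyl (2E)-4-[(1S,6R)-3-[(1E)-hept-1-en-1-yl]-4-(hydroxymethyl)-2,5-dioxo-7-oxabicyclo[4.1.0]hept-3-en-1-yl]-2-methylbut-2-enoate
Product: 24 tert-butyl (2E)-4-[(1S,5R,6S)-3-[(1E)-hept-1-en-1-yl]-5-hydroxy-4-(hydroxymethyl)-2-oxo-7-oxabicyclo[4.1.0]hept-3-en-1-yl]-2-methylbut-2-enoate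
Conditions: (R)-2-methyl-CBS-oxazaborolidine [(3aR)-1-methyl-3,3-diphenyltetrahydro-1H,3H-pyrrolo[1,2-c][1,3,2]oxazaborole, C18H20BNO] (0.5 equiv), catecholborane (3.5 equiv), CH2Cl2/toluene, −78 °C to −40 °C; MeOH quench
Reagents that add atoms: none
Why: In this Corey–Bakshi–Shibata reduction under reagent control the less hindered C5 carbonyl (the CH2OH being masked in situ as its catechol borate) binds the catalyst boron on the lone pair next to the small epoxide carbon, and catalyst-bound catecholborane delivers hydride to the face carrying the oxirane oxygen, setting C5 as R with the hydroxyl anti to the epoxide.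

Step 15
Reactants: 24 tert-butyl (2E)-4-[(1S,5R,6S)-3-[(1E)-hept-1-en-1-yl]-5-hydroxy-4-(hydroxymethyl)-2-oxo-7-oxabicyclo[4.1.0]hept-3-en-1-yl]-2-methylbut-2-enoate
Product: 25 (2E)-4-[(1S,5R,6S)-3-[(1E)-hept-1-en-1-yl]-5-hydroxy-4-(hydroxymethyl)-2-oxo-7-oxabicyclo[4.1.0]hept-3-en-1-yl]-2-methylbut-2-enoic acid
Conditions: CF3CO2H/CH2Cl2 (1:4), 0 °C to rt; aq NaHCO3/MeOH work-up, then acidify to pH 3
Reagents that add atoms: none
Why: Acidolysis of the tert-butyl ester (alkyl–oxygen cleavage with loss of isobutene) frees the acid without touching the keto-epoxide or any stereocentre.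

## Compound list

1 | 2-bromopropanoic acid (racemic) | CC(Br)C(=O)O | starting material
2 | tert-butyl 2-bromopropanoate (racemic) | CC(Br)C(=O)OC(C)(C)C | intermediate
3 | (1-tert-butoxy-1-oxopropan-2-yl)triphenylphosphonium bromide (racemic) | CC(C(=O)OC(C)(C)C)[P+](c1ccccc1)(c1ccccc1)c1ccccc1.[Br-] | intermediate
4 | tert-butyl 2-(triphenyl-λ5-phosphanylidene)propanoate | CC(C(=O)OC(C)(C)C)=P(c1ccccc1)(c1ccccc1)c1ccccc1 | intermediate
5 | hept-1-yne | CCCCCC#C | starting material
6 | chlorobis(cyclopentadienyl)[(1E)-hept-1-en-1-yl]zirconium (not isolated) | CCCCC/C=C/[Zr](Cl)(C1C=CC=C1)C1C=CC=C1 | intermediate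
7 | (1E)-1-iodohept-1-ene | CCCCC/C=C/I | intermediate
8 | (1E)-hept-1-en-1-yllithium (not isolated) | CCCCC/C=C/[Li] | intermediate
9 | tributyl[(1E)-hept-1-en-1-yl]stannane | CCCCC/C=C/[Sn](CCCC)(CCCC)CCCC | intermediate
10 | 2-methoxyfuran | COc1ccco1 | starting material
11 | methyl 3-bromoprop-2-ynoate | COC(=O)C#CBr | starting material
12 | methyl 3-bromo-1-methoxy-7-oxabicyclo[2.2.1]hepta-2,5-diene-2-carboxylate (racemic; not isolated) | COC(=O)C1=C(Br)C2C=CC1(OC)O2 | intermediate
13 | methyl 2-bromo-3-hydroxy-6-methoxybenzoate | COC(=O)c1c(Br)c(O)ccc1OC | intermediate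
14 | 3-bromoprop-1-ene (allyl bromide) | C=CCBr | starting material
15 | methyl 2-bromo-6-methoxy-3-(prop-2-en-1-yloxy)benzoate | COC(=O)c1c(Br)c(OCC=C)ccc1OC | intermediate
16 | methyl 2-bromo-3-hydroxy-6-methoxy-4-(prop-2-en-1-yl)benzoate | COC(=O)c1c(Br)c(O)c(CC=C)cc1OC | intermediate
17 | 2-bromo-3-(hydroxymethyl)-4-methoxy-6-(prop-2-en-1-yl)phenol | COc1cc(CC=C)c(O)c(Br)c1CO | intermediate
18 | 2-bromo-3-(hydroxymethyl)-4,4-dimethoxy-6-(prop-2-en-1-yl)cyclohexa-2,5-dien-1-one (achiral) | C=CCC1=CC(OC)(OC)C(CO)=C(Br)C1=O | intermediate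
19 | 2-[5-bromo-4-(hydroxymethyl)-3,3-dimethoxy-6-oxocyclohexa-1,4-dien-1-yl]acetaldehyde (not isolated) | O=CCC1=CC(OC)(OC)C(CO)=C(Br)C1=O | intermediate
20 | tert-butyl (2E)-4-[5-bromo-4-(hydroxymethyl)-3,3-dimethoxy-6-oxocyclohexa-1,4-dien-1-yl]-2-methylbut-2-enoate | O=C1C(Br)=C(CO)C(OC)(OC)C=C1C/C=C(\C)C(=O)OC(C)(C)C | intermediate
21 | tert-butyl (2E)-4-[(1S,6R)-3-bromo-4-(hydroxymethyl)-5,5-dimethoxy-2-oxo-7-oxabicyclo[4.1.0]hept-3-en-1-yl]-2-methylbut-2-enoate | BrC1=C(CO)C(OC)(OC)[C@@H]2O[C@]2(C/C=C(\C)C(=O)OC(C)(C)C)C1=O | intermediate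
22 | tert-butyl (2E)-4-[(1S,6R)-3-[(1E)-hept-1-en-1-yl]-4-(hydroxymethyl)-5,5-dimethoxy-2-oxo-7-oxabicyclo[4.1.0]hept-3-en-1-yl]-2-methylbut-2-enoate (not isolated) | CCCCC/C=C/C1=C(CO)C(OC)(OC)[C@@H]2O[C@]2(C/C=C(\C)C(=O)OC(C)(C)C)C1=O | intermediate
23 | tert-butyl (2E)-4-[(1S,6R)-3-[(1E)-hept-1-en-1-yl]-4-(hydroxymethyl)-2,5-dioxo-7-oxabicyclo[4.1.0]hept-3-en-1-yl]-2-methylbut-2-enoate | CCCCC/C=C/C1=C(CO)C(=O)[C@@H]2O[C@]2(C/C=C(\C)C(=O)OC(C)(C)C)C1=O | intermediate
24 | tert-butyl (2E)-4-[(1S,5R,6S)-3-[(1E)-hept-1-en-1-yl]-5-hydroxy-4-(hydroxymethyl)-2-oxo-7-oxabicyclo[4.1.0]hept-3-en-1-yl]-2-methylbut-2-enoate (hydroxyl anti to the oxirane) | CCCCC/C=C/C1=C(CO)[C@@H](O)[C@@H]2O[C@]2(C/C=C(\C)C(=O)OC(C)(C)C)C1=O | intermediate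
25 | (2E)-4-[(1S,5R,6S)-3-[(1E)-hept-1-en-1-yl]-5-hydroxy-4-(hydroxymethyl)-2-oxo-7-oxabicyclo[4.1.0]hept-3-en-1-yl]-2-methylbut-2-enoic acid | CCCCC/C=C/C1=C(CO)[C@@H](O)[C@@H]2O[C@]2(C/C=C(\C)C(=O)O)C1=O | target

## Step count and risks

Total step count: 15 (steps 1–3 make ylide 4, steps 4–5 make stannane 9, steps 6–15 build and finish the core).
Longest linear sequence: 10 steps (steps 6 to 15, from 10 or 11 to 25).

Steps most likely to fail:

Risk 1 (step 6, cycloaddition/aromatisation). The electron-rich furan may polymerise, or the minor regioisomer may form. The fallback builds the same arene by directed metalation instead of cycloaddition. It sets out from allyl bromide 14 (the only route compound it needs) together with bought hydroquinone F1, and comes back to the route at 15. Hydroquinone F1, used in excess, is monomethylated (MeI, K2CO3, acetone) to 4-methoxyphenol F2. Bromination ortho to the free hydroxyl (Br2, CH2Cl2, 0 °C) gives 2-bromo-4-methoxyphenol F3. O-Allylation with 14 (K2CO3, DMF) gives 2-bromo-4-methoxy-1-(prop-2-en-1-yloxy)benzene F4. Deprotonation of F4 at the carbon flanked by bromine and methoxy (LiN(i-Pr)2, THF, −78 °C) and trapping with ClCO2Me gives 15 with unambiguous regiochemistry.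

Risk 2 (step 12, asymmetric epoxidation). The ee may be insufficient on this trisubstituted enone, or the sense may be opposite to the one assumed. The fallback replaces asymmetric induction by resolution; it sets out from 20 and comes back at 21. Untemplated nucleophilic epoxidation of 20 (t-BuOOH, 1,8-diazabicyclo[5.4.0]undec-7-ene, CH2Cl2, 0 °C) gives the racemic epoxide F5 with the same regiochemistry. Its primary alcohol is esterified with (2S)-2-methoxy-2-phenylacetic acid (dicyclohexylcarbodiimide, 4-dimethylaminopyridine, CH2Cl2). The two diastereomeric esters are separated on silica or by preparative HPLC. The (1S,6R) mandelate-type ester F6, assigned by crystallography, is cleaved with K2CO3 in MeOH at 0 °C to give enantiopure 21.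

Risk 3 (step 14, catalyst-controlled reduction). The catalyst may not override the substrate's preference for hydride attack anti to the oxirane oxygen.

Further compounds
F1 | step 6 | benzene-1,4-diol (hydroquinone) | Oc1ccc(O)cc1
F2 | step 6 | 4-methoxyphenol | COc1ccc(O)cc1
F3 | step 6 | 2-bromo-4-methoxyphenol | COc1ccc(O)c(Br)c1
F4 | step 6 | 2-bromo-4-methoxy-1-(prop-2-en-1-yloxy)benzene | COc1ccc(OCC=C)c(Br)c1
F5 | step 12 | racemic tert-butyl (2E)-4-[(1RS,6SR)-3-bromo-4-(hydroxymethyl)-5,5-dimethoxy-2-oxo-7-oxabicyclo[4.1.0]hept-3-en-1-yl]-2-methylbut-2-enoate (cis-fused epoxide) | BrC1=C(CO)C(OC)(OC)C2OC2(C/C=C(\C)C(=O)OC(C)(C)C)C1=O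
F6 | step 12 | (2S)-2-methoxy-2-phenylacetate of the primary alcohol of 21, ring configuration (1S,6R) as in 21 | BrC1=C(COC(=O)[C@@H](OC)c3ccccc3)C(OC)(OC)[C@@H]2O[C@]2(C/C=C(\C)C(=O)OC(C)(C)C)C1=O
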